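## Retrosynthetic overview
1. Kanzonol S comes from its catechol bis-TBS ether by fluoride desilylation. Ring B is bought, as protocatechualdehyde.
2. The bis-TBS flavanone comes from one acyclic (S)-δ-hydroxy-β-diketone carrying a dioxinone, in a single flask. Ring C closes first (O1–C8a cyclodehydration, C2–O bond untouched). Ring A closes second (dioxinone → acylketene, C4a–C5 closure, aromatisation).
3. The acyclic chain comes from a C4–C4a polyanion Claisen union of an (S)-β-hydroxy ester with an allylated keto-dioxinone, followed by lipase acetylation of the primary alcohol.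
4. The (S)-β-hydroxy ester comes from a catalytic asymmetric acetate aldol, which sets C2.
5. The allylated keto-dioxinone comes from a Tsuji–Trost reaction with isoprene monoxide on the only acidic CH2. This fixes C8 regiochemistry and the E-alkene.

Assumptions:
- The C–H stereocentre between the ketone and the dioxinone (future C8) is left undefined, because aromatisation destroys it.
- Racemic isoprene monoxide is used, because its stereocentre is lost in the π-allyl complex.
- The (S,S) catalyst series in step 2 is taken as the one giving Si-face addition. If the rotation of the aldol product shows the opposite sense, the antipode is used.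

## Route

Step 1
Reactants: 1 3,4-dihydroxybenzaldehyde
Product: 2 3,4-bis(tert-butyldimethylsilyloxy)benzaldehyde
Conditions: TBSCl (2.3 equiv), imidazole (5 equiv), DMF, 0 °C → rt
Reagents that add atoms: tert-butyldimethylsilyl chloride, CC(C)(C)[Si](C)(C)Cl
Why: Standard Corey silylation masks both acidic catechol OH groups against SiCl4, LDA and ketene chemistry, and no stereocentre is involved.

Step 2
Reactants: 2 3,4-bis(tert-butyldimethylsilyloxy)benzaldehyde; 3 1-(tert-butyldimethylsilyloxy)-1-methoxyethene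
Product: 4 methyl (3S)-3-[3,4-bis(tert-butyldimethylsilyloxy)phenyl]-3-hydroxypropanoate
Conditions: SiCl4 (1.1 equiv), (S,S)-BINAM-derived bisphosphoramide (5 mol %), CH2Cl2, −78 °C; sat. aq NaHCO3, 0 °C
Reagents that add atoms: none
Why: In this Lewis-base-activated SiCl4 Mukaiyama acetate aldol (Denmark type), the chiral phosphoramide-bound silyl cation activates ArCHO and an open transition state leaves only the Si face accessible to the ketene acetal, which sets the future C2 as (S) (aromatic aldehydes typically ≥95:5 er).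

Step 3
Reactants: 5 2,2,6-trimethyl-4H-1,3-dioxin-4-one
Product: 6 2,2-dimethyl-6-(2-oxopropyl)-4H-1,3-dioxin-4-one
Conditions: 5 (2 equiv), LiHMDS (2 equiv), THF, −78 °C; AcCl (1 equiv), −78 → −20 °C; 1 M HCl
Reagents that add atoms: acetyl chloride, CC(=O)Cl
Why: This is a vinylogous (γ-selective) Claisen-type C-acylation of the lithium dienolate of the dioxinone, in which the second equivalent of dienolate absorbs the acidic proton of the product.

Step 4
Reactants: 6 2,2-dimethyl-6-(2-oxopropyl)-4H-1,3-dioxin-4-one; 7 2-methyl-2-vinyloxirane (racemic)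
Product: 8 6-[(5E)-7-hydroxy-6-methyl-2-oxohept-5-en-3-yl]-2,2-dimethyl-4H-1,3-dioxin-4-one
Conditions: Pd(PPh3)4 (3 mol %), 6 (1.2 equiv), THF, 0 °C → rt
Reagents that add atoms: none
Why: In this neutral Tsuji–Trost allylic alkylation, Pd(0) opens the vinyl epoxide to a zwitterionic π-allyl whose alkoxide deprotonates the only acidic CH2 of 6 (future C8), the soft carbanion attacks the unsubstituted terminus (1,4-addition), and the preferred syn placement of CH2O− gives the (E)-alkene.

Step 5
Reactants: 8 6-[(5E)-7-hydroxy-6-methyl-2-oxohept-5-en-3-yl]-2,2-dimethyl-4H-1,3-dioxin-4-one; 4 methyl (3S)-3-[3,4-bis(tert-butyldimethylsilyloxy)phenyl]-3-hydroxypropanoate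
Product: 9 6-[(2E,10S)-10-[3,4-bis(tert-butyldimethylsilyloxy)phenyl]-1,10-dihydroxy-2-methyl-6,8-dioxodec-2-en-5-yl]-2,2-dimethyl-4H-1,3-dioxin-4-one (drawn as the open keto form)
Conditions: 8 (2.2 equiv), LDA (6.8 equiv), THF, −78 → −40 °C; add 4 pre-treated with LDA (1.0 equiv), −78 → −20 °C; AcOH, −78 °C, pH 5 buffer (excess 8 recovered)
Reagents that add atoms: none
Why: In this Harris–Weiler polyanion cross-Claisen, the alkoxide/enolate/terminal-carbanion trianion of 8 reacts at its most basic site (the CH3, future C4a) with the ester, as in dianion acylations of keto-dioxinones and Claisen condensations on unprotected β-hydroxy esters, while the lithium alkoxide of 4 blocks E1cB elimination so the (S)-carbinol is untouched.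

Step 6
Reactants: 9 6-[(2E,10S)-10-[3,4-bis(tert-butyldimethylsilyloxy)phenyl]-1,10-dihydroxy-2-methyl-6,8-dioxodec-2-en-5-yl]-2,2-dimethyl-4H-1,3-dioxin-4-one
Product: 10 (2E,10S)-10-[3,4-bis(tert-butyldimethylsilyloxy)phenyl]-5-(2,2-dimethyl-4-oxo-4H-1,3-dioxin-6-yl)-10-hydroxy-2-methyl-6,8-dioxodec-2-en-1-yl acetate
Conditions: Novozym 435 (CAL-B), isopropenyl acetate (3 equiv), MTBE, 30 °C
Reagents that add atoms: isopropenyl acetate, CC(=C)OC(C)=O
Why: This lipase-catalysed irreversible transesterification at neutral pH acetylates only the unhindered primary allylic alcohol, because the doubly bulky secondary benzylic carbinol and the enols are not CAL-B substrates and no base is present to trigger premature aromatisation.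

Step 7
Reactants: 10 (2E,10S)-10-[3,4-bis(tert-butyldimethylsilyloxy)phenyl]-5-(2,2-dimethyl-4-oxo-4H-1,3-dioxin-6-yl)-10-hydroxy-2-methyl-6,8-dioxodec-2-en-1-yl acetate
Product: 13 (2S)-8-[(E)-4-acetoxy-3-methylbut-2-enyl]-2-[3,4-bis(tert-butyldimethylsilyloxy)phenyl]-5,7-dihydroxychroman-4-one, via dihydropyranone-dioxinone 11 (not isolated), via acylketene 12 (not isolated)
Conditions: PPTS (10 mol %), 4 Å MS, PhMe (5 mM), 45 °C until 10 is consumed; then 110 °C, N2 sweep, 1 h
Reagents that add atoms: none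
Why: Proposed new method: mild acid closes the δ-hydroxy-β-diketone to dihydropyranone 11 by hemiketalisation/dehydration at C8a (the C2–O bond is never broken, so (S) is retained, and O1 ends up next to the side-chain carbon, so only the 8-isomer can form), then retro-[4+2] loss of acetone at 110 °C gives acylketene 12, whose enol form is a dienylketene (C5=C6–C7=C8–C8a=C4a) that closes C5–C4a by 6π-electrocyclisation/C-acylation and tautomerises to the phloroglucinol ring; the closest known reaction types are acid cyclisation of δ-hydroxy-β-diketones to 2,3-dihydro-4-pyranones, dioxinone-to-acylketene late-stage aromatisation of polyketide chains, and the final dienylketene electrocyclisation of the Danheiser benzannulation.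

Step 8
Reactants: 13 (2S)-8-[(E)-4-acetoxy-3-methylbut-2-enyl]-2-[3,4-bis(tert-butyldimethylsilyloxy)phenyl]-5,7-dihydroxychroman-4-one
Product: 14 Kanzonol S, (2S)-8-[(E)-4-acetoxy-3-methylbut-2-enyl]-2-(3,4-dihydroxyphenyl)-5,7-dihydroxychroman-4-one
Conditions: Et3N·3HF (6 equiv), THF, 0 °C → rt
Reagents that add atoms: none
Why: This fluoride desilylation of aryl silyl ethers runs in a slightly acidic medium that leaves the allylic acetate intact and avoids the base-induced retro-oxa-Michael racemisation of the flavanone C2.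

## Compound list
1 | 3,4-dihydroxybenzaldehyde | O=Cc1ccc(O)c(O)c1 | starting material
2 | 3,4-bis(tert-butyldimethylsilyloxy)benzaldehyde | O=Cc1ccc(O[Si](C)(C)C(C)(C)C)c(O[Si](C)(C)C(C)(C)C)c1 | intermediate
3 | 1-(tert-butyldimethylsilyloxy)-1-methoxyethene | C=C(OC)O[Si](C)(C)C(C)(C)C | starting material
4 | methyl (3S)-3-[3,4-bis(TBSO)phenyl]-3-hydroxypropanoate | COC(=O)C[C@H](O)c1ccc(O[Si](C)(C)C(C)(C)C)c(O[Si](C)(C)C(C)(C)C)c1 | intermediate
5 | 2,2,6-trimethyl-4H-1,3-dioxin-4-one | CC1=CC(=O)OC(C)(C)O1 | starting material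
6 | 2,2-dimethyl-6-(2-oxopropyl)-4H-1,3-dioxin-4-one | CC(=O)CC1=CC(=O)OC(C)(C)O1 | intermediate
7 | 2-methyl-2-vinyloxirane (racemic) | CC1(C=C)CO1 | starting material
8 | 6-[(5E)-7-hydroxy-6-methyl-2-oxohept-5-en-3-yl]-2,2-dimethyl-4H-1,3-dioxin-4-one | CC(=O)C(C/C=C(\C)CO)C1=CC(=O)OC(C)(C)O1 | intermediate
9 | (E,S)-hydroxy-diketo-dioxinone diol | CC1(C)OC(=O)C=C(O1)C(C/C=C(\C)CO)C(=O)CC(=O)C[C@H](O)c1ccc(O[Si](C)(C)C(C)(C)C)c(O[Si](C)(C)C(C)(C)C)c1 | intermediate
10 | (E,S)-hydroxy-diketo-dioxinone primary acetate | CC1(C)OC(=O)C=C(O1)C(C/C=C(\C)COC(C)=O)C(=O)CC(=O)C[C@H](O)c1ccc(O[Si](C)(C)C(C)(C)C)c(O[Si](C)(C)C(C)(C)C)c1 | intermediate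
11 | (2E)-5-[(2S)-2-[3,4-bis(TBSO)phenyl]-4-oxo-3,4-dihydro-2H-pyran-6-yl]-5-(2,2-dimethyl-4-oxo-4H-1,3-dioxin-6-yl)-2-methylpent-2-en-1-yl acetate (not isolated) | CC1(C)OC(=O)C=C(O1)C(C/C=C(\C)COC(C)=O)C1=CC(=O)C[C@@H](c2ccc(O[Si](C)(C)C(C)(C)C)c(O[Si](C)(C)C(C)(C)C)c2)O1 | intermediate
12 | (2E)-5-[(2S)-2-[3,4-bis(TBSO)phenyl]-4-oxo-3,4-dihydro-2H-pyran-6-yl]-2-methyl-6,8-dioxoocta-2,7-dien-1-yl acetate, acylketene (not isolated) | O=C=CC(=O)C(C/C=C(\C)COC(C)=O)C1=CC(=O)C[C@@H](c2ccc(O[Si](C)(C)C(C)(C)C)c(O[Si](C)(C)C(C)(C)C)c2)O1 | intermediate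
13 | (2S)-8-[(E)-4-acetoxy-3-methylbut-2-enyl]-2-[3,4-bis(TBSO)phenyl]-5,7-dihydroxychroman-4-one | CC(=O)OC/C(C)=C/Cc1c(O)cc(O)c2c1O[C@H](c1ccc(O[Si](C)(C)C(C)(C)C)c(O[Si](C)(C)C(C)(C)C)c1)CC2=O | intermediate
14 | Kanzonol S | CC(=O)OC/C(C)=C/Cc1c(O)cc(O)c2c1O[C@H](c1ccc(O)c(O)c1)CC2=O | target

## Step count
- Total steps: 8.
- Longest linear sequence: 6 (steps 1, 2, 5, 6, 7, 8; equally steps 3, 4, 5, 6, 7, 8).

## Steps most likely to fail

**Step 7 (double ring closure).** Three things can go wrong. The ketene may be intercepted by residual water or by product phenols. A 2-pyrone may form if heating starts before ring C is closed. Some racemisation may occur through enolisation and ring opening.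

The fallback sets out from 10 and comes back at 13. Ring C is closed on its own (TFA, CH2Cl2, 0 °C) and 11 is isolated. Heating 11 with MeOH (10 equiv) in PhMe at 110 °C in a sealed tube traps the ketene as the methyl β-keto ester F1. Ring A is then closed ionically instead of pericyclically, by Mg(II)-templated soft enolisation (MgBr2·OEt2, iPr2NEt, CH2Cl2, rt). Only the very acidic C8–H is removed, and the vinylogous enolate acylates at C4a. This is a Dieckmann-type biomimetic Claisen cyclisation of a triketo ester, and it gives 13 after tautomerisation.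

**Step 5 (polyanion Claisen).** The methyl ester is deactivated by the neighbouring alkoxide. Proton transfer may compete with acylation, and the trianion may decompose above −20 °C.

The fallback sets out from 4 (with 8) and comes back at 10. It makes the C4–C4a bond by aldol addition and corrects the oxidation level afterwards:
- TESCl/imidazole converts 4 into the TES-protected hydroxy ester F2.
- DIBAL-H (−78 °C) gives the β-silyloxy aldehyde F3.
- F3 reacts at −78 °C with the trianion of 8 to give the aldol diol F4, an inconsequential epimer mixture at the new carbinol.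
- CAL-B/isopropenyl acetate acetylates only the primary alcohol, giving the hydroxy ketone acetate F5.
- Dess–Martin periodinane oxidises the β-hydroxy ketone to the TES-protected β-diketone F6.
- AcOH–THF–H2O removes the TES group to deliver 10.

**Step 4 (vinyl epoxide allylation).** The E/Z ratio may be modest, and some 1,2-adduct or double alkylation may form.

The fallback sets out from 6 and comes back at 8. Commercial, geometrically pure (E)-4-acetoxy-2-methylbut-2-enal (CC(=O)OC/C=C(\C)C=O) is used as the π-allyl precursor (Pd(PPh3)4, Et3N, THF). γ-Substitution gives the thermodynamically locked (E)-enal F7. Luche reduction (NaBH4, CeCl3·7H2O, MeOH, −78 °C) then reduces only the aldehyde to give 8.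

## Further compounds
F1 | step 7 | methyl (6E)-8-acetoxy-4-[(2S)-2-[3,4-bis(TBSO)phenyl]-4-oxo-3,4-dihydro-2H-pyran-6-yl]-7-methyl-3-oxooct-6-enoate | COC(=O)CC(=O)C(C/C=C(\C)COC(C)=O)C1=CC(=O)C[C@@H](c2ccc(O[Si](C)(C)C(C)(C)C)c(O[Si](C)(C)C(C)(C)C)c2)O1
F2 | step 5 | methyl (3S)-3-[3,4-bis(TBSO)phenyl]-3-(triethylsilyloxy)propanoate | COC(=O)C[C@H](O[Si](CC)(CC)CC)c1ccc(O[Si](C)(C)C(C)(C)C)c(O[Si](C)(C)C(C)(C)C)c1
F3 | step 5 | (3S)-3-[3,4-bis(TBSO)phenyl]-3-(triethylsilyloxy)propanal | O=CC[C@H](O[Si](CC)(CC)CC)c1ccc(O[Si](C)(C)C(C)(C)C)c(O[Si](C)(C)C(C)(C)C)c1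
F4 | step 5 | aldol diol (C4 carbinol, primary OH free, O-TES) | CC1(C)OC(=O)C=C(O1)C(C/C=C(\C)CO)C(=O)CC(O)C[C@H](O[Si](CC)(CC)CC)c1ccc(O[Si](C)(C)C(C)(C)C)c(O[Si](C)(C)C(C)(C)C)c1
F5 | step 5 | aldol primary acetate (C4 carbinol, O-TES) | CC1(C)OC(=O)C=C(O1)C(C/C=C(\C)COC(C)=O)C(=O)CC(O)C[C@H](O[Si](CC)(CC)CC)c1ccc(O[Si](C)(C)C(C)(C)C)c(O[Si](C)(C)C(C)(C)C)c1
F6 | step 5 | O-TES ether of 10 | CC1(C)OC(=O)C=C(O1)C(C/C=C(\C)COC(C)=O)C(=O)CC(=O)C[C@H](O[Si](CC)(CC)CC)c1ccc(O[Si](C)(C)C(C)(C)C)c(O[Si](C)(C)C(C)(C)C)c1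
F7 | step 4 | (2E)-5-(2,2-dimethyl-4-oxo-4H-1,3-dioxin-6-yl)-2-methyl-6-oxohept-2-enal | CC(=O)C(C/C=C(\C)C=O)C1=CC(=O)OC(C)(C)O1
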